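## Structural features

The target is a sesquiterpenyl benzoxazole: a bicyclic C15 terpene unit is joined through one methylene carbon (C11) to C7 of a 2-methyl-1,3-benzoxazole that also carries a methoxy group at C5 and a free hydroxyl at C6. The terpene part is a cis-fused decalin in which ring A (C1–C5, C10) holds the trisubstituted C3=C4 alkene with a methyl on C4, and ring B (C5–C10) holds four contiguous stereocentres: quaternary C5 (methyl), C10 (ring-fusion CH), quaternary C9 (methyl and C11) and C8 (CH–CH3). The C8 and C9 methyls are cis to each other and trans to H-10, while the C5 methyl is cis to H-10; the absolute configuration is 5R,8S,9R,10S. The benzylic carbon C11 is neopentylic and sits on an arene carbon flanked by two oxygenated carbons, so the C11–aryl bond is congested on both sides. Fragile features are the C3=C4 alkene (acid-promoted migration or cation chemistry, hydrogenation), the very electron-rich oxygenated arene before and after nitrogen is introduced (air oxidation), and the benzoxazole, whose C2 position and 2-methyl protons do not tolerate organolithium reagents. The real difficulty lies in the two quaternary carbons C5 and C9, which stand 1,3 to each other across C10 with their methyls on opposite faces, and in setting C8, C9 and C10 in absolute terms with no stereocentre to start from. The key step uses the fact that C8, C9 and C10 of ring B, together with C7 and the formyl-derived C11, correspond atom for atom to an exo [4+2] adduct of an E-configured α-methyl enal (C8=C9) with a 1-vinylcyclohexene (C7=C6–C5=C10), which also leaves the C5=C6 alkene beside a masked C4 ketone for the later work on C5 and C4.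

## Logic of the disconnections

24 to 23 to 22 to 21: the oxazole bonds C2–O and C2=N are cut to an orthoester carbon and 23, and the C–N bond of 23 is traced through the azo group of 22 to a ring C–H of 21. The heterocycle holds the only nitrogen and would not survive the organometallic and dissolving-metal steps, so it is made last. The arene simplifies to a plain resorcinol. The forward steps must put nitrogen on one ring position only, under non-acidic and non-oxidising conditions, and close the ring before 23 can oxidise.

21 to 20: the two O–CH2OCH3 bonds are cut (protecting groups). The phenols have to be masked for lithiation, for the Li/NH3 steps and for enolate chemistry. The demand is a removal that leaves the C3=C4 alkene in place.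

20 to 19 to 17 (through 18): the C4–CH3 bond is cut to give 19, and the C4–O bond of 19 is traced through 18 to the carbonyl of 17. Because C5 is quaternary, the ketone can enolise only towards C3, so the alkene position is fixed by constitution. One methyl and the alkene are traded for a carbonyl. The forward coupling must work on a hindered alkenyl triflate next to a quaternary carbon.

17 to 15 (through 16): the C5–CH3 bond (with the C6–H bond) is cut by a reductive methylation transform. The C4 enone makes C5 the only nucleophilic carbon after two-electron reduction. This removes the second quaternary stereocentre. The forward step must deliver the methyl to the face of H-10 and must not reduce the arene.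

15 to 14: the C4 carbonyl is retraced to its dioxolane. The ketone stays masked while organolithium and Li/NH3 are used. The demand is hydrolysis that spares the aryl methoxymethyl ethers.

14 to 6 and 11 (through 12 and 13): the C11–C1' bond is cut, with oxygen restored on C11, which leads to 6 and to 12, the lithiated form of 11. This is the most convergent bond, it is made at a carbon that ends as a non-stereogenic CH2, and the formyl group is delivered directly by the cycloaddition, so no redox or protecting steps are spent on C11. The forward step must add a 2,6-dioxygenated aryllithium to a neopentyl aldehyde and then remove the benzylic oxygen without touching the ketal or the C5=C6 alkene.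

11 to 10 to 8 to 7 (through 9): the O–CH3 bond, the aryl C–O bond (retraced to the formyl carbon) and the two O–CH2OCH3 bonds are cut in turn. This gives the 1,2,4-trioxygenated pattern from a cheap dioxygenated aldehyde. The demand is aryl (not hydride) migration in the oxidation.

6 to 4 and 5: the C9–C10 and C7–C8 bonds are cut in a retro-[4+2] sense. Ring B and three stereocentres disappear at once and both fragments are achiral. The forward step needs ortho regiochemistry, exo topology and control of the enantiotopic face by a chiral Lewis acid, in the presence of an acid-sensitive ketal.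

4 to 3 to 2 to 1: the C6–vinyl bond (spiro numbering) is cut to give 3 and a vinylboron reagent, the dioxolane of 3 is retraced to the ketone of 2, and the C–I bond of 2 to the enone C–H of 1. The ketal is installed before the coupling so that a free 2-vinyl enone, which would dimerise, never appears.

## Other disconnections considered

Alternative 1: The cut goes through C5–C10 and C1–C2, so both rings open to the acyclic triene A1, a (Z)-2-silyloxy-1,3-diene tethered through C6–C9 to a vinyl group. Heating A1 would close rings A and B in one intramolecular Diels–Alder reaction to the silyl enol ether A2.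
- In its favour: two rings and two bonds are formed in one step, against one ring in the chosen plan, which is the better figure. The enol ether of A2 lies exactly at C3=C4, where the C4 substituent and the alkene are needed. No Lewis acid meets an acid-sensitive ketal, and the arene is carried from the start.
- Against it here: A2 has hydrogen at C5, without control, and no C5 methyl. Introducing the methyl would mean unmasking the C4 carbonyl of A2 and alkylating at the more substituted α-carbon C5 in competition with C3, whereas the regiodefined enol ether points to C3. C8 and the quaternary C9 would have to be built on an open chain. C10 would be set only by the conformational bias of the tether, and the unactivated vinyl dienophile calls for high temperature.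
- Comparison: on ring construction the alternative is ahead. On stereocontrol at C5, C9 and C10 the chosen plan is expected to be clearly ahead, since its three centres follow from alkene geometry, exo topology and a catalyst. Mechanistically both are [4+2] reactions, but only the chosen one has an external handle on absolute configuration. In step count the acyclic stereocentres and the missing angular methyl are expected to cost more than the one-step ring formation saves.

Alternative 2: The cut is at C5–C6, with C3–C8 reconnected in the precursor, which leads to the 2-vinylbicyclo[2.2.2]oct-5-en-2-ol A3. KN(SiMe3)2 would form the alkoxide of A3, and the anionic oxy-Cope rearrangement would give the cis-fused decalenone A4.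
- In its favour: the [3,3] shift is suprafacial within a rigid bicycle, so the cis ring fusion, the quaternary C5 methyl and the C3=C4 alkene with its C4 methyl would all arise stereospecifically in one step. On these points it is better than the chosen plan, which needs a reductive methylation, a triflation and a cross-coupling for the same result.
- Against it here: C8 emerges as a ketone, so the C8 methyl and its configuration would have to be added afterwards at a carbonyl flanked by quaternary C9 (olefination, then face-selective and chemoselective reduction beside the C3=C4 alkene). A3 itself needs a quaternary C9 next to a tertiary carbinol of defined configuration, in enantiopure form.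
- Comparison: structurally the alternative solves C5 and C4 more elegantly, while the chosen plan solves C8 and C9, which come directly from the E-enal. Both key steps are stereospecific pericyclic reactions. In step count the short access to 4 and 5 is expected to outweigh the steps saved after A4.

Alternative 3: The cut lies inside the arene (C5'–C6'), which unravels to the 4-hydroxy-4-(trimethylsilylethynyl)cyclobutenone A5. Thermolysis would open the four-membered ring of A5 electrocyclically to the ketene stage, and ring closure onto the alkyne followed by hydrogen transfer would give the benzoquinone A6.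
- In its favour: every ring position of A6 is differentiated (alkoxy, silyl, two carbonyls), so nitrogen could enter by ipso substitution of silicon, without relying on the directing effects of a resorcinol. On arene regiocontrol this is better than the chosen endgame.
- Against it here: it says nothing about C5, C8, C9 and C10, so the complete decalin must come from another route and must then be used as a neopentyl C11 nucleophile to build A5. After A6 several adjustments remain (reduction, differentiation of the two hydroxyls, removal of the isopropyl group, silicon-to-nitrogen exchange).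
- Comparison: structurally it addresses the easier half of the molecule. Mechanistically a thermal electrocyclic opening and diradical closure replaces a directed lithiation and an azo coupling. In step count it is expected to be longer, and it would still need a decalin synthesis such as the chosen one.

Key step: step 4

Remarks on the chemistry:
- Decalin carbons are numbered C1–C10, with C11 on C9 (ring A = C1–C5, C10; ring B = C5–C10). "Decal-5-ene" means the C5=C6 alkene. α is the face of H-10, β the face of the C8 and C9 methyls. Arene carbons carry primes, C1' bearing C11.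
- The choice of the (3aR)-configured catalyst in step 4 rests on the accepted transition-state model for oxazaborolidinium-bound α-substituted enals; the sense of induction is an assumption of the plan.

## Route

Step 1
Reactants: 1 cyclohex-2-en-1-one
Product: 2 2-iodocyclohex-2-en-1-one
Conditions: I2, K2CO3, 4-(dimethylamino)pyridine (cat.), THF/H2O 1:1, rt
Reagents that add atoms: iodine, II
Why: α-Iodination of an enone by a Baylis–Hillman-type sequence: the amine adds in a conjugate sense, the enolate is iodinated and the amine is expelled again. No stereocentre is involved.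

Step 2
Reactants: 2 2-iodocyclohex-2-en-1-one
Product: 3 6-iodo-1,4-dioxaspiro[4.5]dec-6-ene
Conditions: ethane-1,2-diol, p-toluenesulfonic acid monohydrate (cat.), cyclohexane, reflux, Dean–Stark trap
Reagents that add atoms: ethane-1,2-diol, OCCO
Why: Acid-catalysed ketalisation with azeotropic removal of water. With the halogen on the α-carbon the alkene stays next to the spiro centre, as is usual for 2-halocycloalkenone ketals.

Step 3
Reactants: 3 6-iodo-1,4-dioxaspiro[4.5]dec-6-ene
Product: 4 6-ethenyl-1,4-dioxaspiro[4.5]dec-6-ene
Conditions: CH2=CHBF3K, PdCl2(dppf) (3 mol%), Cs2CO3, THF/H2O 9:1, 70 °C; product kept cold with BHT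
Reagents that add atoms: potassium ethenyltrifluoroborate, C=C[B-](F)(F)F.[K+]
Why: Suzuki–Miyaura coupling of an alkenyl iodide with an air-stable vinylboron reagent gives the diene without tin. The ketal keeps the diene from the self-dimerisation expected of a free 2-vinyl enone.

Step 4
Reactants: 4 6-ethenyl-1,4-dioxaspiro[4.5]dec-6-ene; 5 (E)-2-methylbut-2-enal
Product: 6 (8S,9R,10S)-4,4-(ethylenedioxy)-8,9-dimethyldecal-5-ene-9-carbaldehyde (8β-CH3; 9β-CH3; 9α-CHO; 10α-H)
Conditions: (3aR)-1-(2-methylphenyl)-3,3-diphenyltetrahydro-1H,3H-pyrrolo[1,2-c][1,3,2]oxazaborole (20 mol%), (CF3SO2)2NH (18 mol%), CH2Cl2, −78 → −40 °C; enal in twofold excess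
Reagents that add atoms: none
Why: The triflimide-activated oxazaborolidine binds the formyl oxygen of 5 (B–O coordination supported by a formyl C–H···O contact), which lowers the LUMO of the s-trans enal, and s-cis 4 then adds in a concerted but asynchronous normal-demand [4+2] cycloaddition. The closest known reaction type is the chiral oxazaborolidinium-catalysed Diels–Alder reaction of α-substituted enals with 1,3-dienes, including 1-vinylcyclohexenes. Ring B closes in the single suprafacial π4s+π2s event that forms C7–C8 and C9–C10 and moves the alkene to C5=C6. C8 and C9 inherit their cis methyls from the E geometry of 5, which is transferred stereospecifically. C10 is set relative to C9 by the exo transition state (formyl turned away from the diene, the α-methyl under it), the normal preference of α-methyl enals, which puts H-10 cis to the formyl carbon. The absolute sense comes from the catalyst: its phenyl group covers one face of the bound enal, and for the (3aR)-catalyst the model leaves the C2 Si face of 5 open, which corresponds to (8S,9R,10S)-6. The step needs ortho regioselectivity (C10 to C9), and this is secured by the larger HOMO coefficient at the unsubstituted vinyl terminus C7 of 4, which pairs with the β-carbon of the enal. It also needs the dioxolane to survive, which the low temperature and the slight excess of oxazaborolidine over acid (no free Brønsted acid) are meant to ensure.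

Step 5
Reactants: 7 2,4-dihydroxybenzaldehyde
Product: 8 2,4-bis(methoxymethoxy)benzaldehyde
Conditions: MOMCl (2.6 equiv; carcinogen, closed transfer), K2CO3, acetone, 0 °C → reflux
Reagents that add atoms: chloromethyl methyl ether, COCCl
Why: Williamson-type O-alkylation of both phenols; the chelated 2-hydroxyl needs the reflux period. The methoxymethyl groups later direct the lithiation and are inert to Li/NH3.

Step 6
Reactants: 8 2,4-bis(methoxymethoxy)benzaldehyde
Product: 10 2,4-bis(methoxymethoxy)phenol, via aryl formate 9 (not isolated)
Conditions: mCPBA, CH2Cl2, 0 °C → rt; aqueous NaHCO3 wash; then K2CO3 (cat.), MeOH, rt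
Reagents that add atoms: 3-chloroperoxybenzoic acid, OOC(=O)c1cccc(Cl)c1
Why: Baeyer–Villiger (Dakin-type) oxidation: the electron-rich aryl group migrates in preference to hydrogen. Base-catalysed methanolysis of the formate releases the phenol.

Step 7
Reactants: 10 2,4-bis(methoxymethoxy)phenol
Product: 11 1-methoxy-2,4-bis(methoxymethoxy)benzene
Conditions: MeI, K2CO3, acetone, reflux
Reagents that add atoms: iodomethane, CI
Why: Williamson methylation of the only free phenol.

Step 8
Reactants: 11 1-methoxy-2,4-bis(methoxymethoxy)benzene; 6 (8S,9R,10S)-4,4-(ethylenedioxy)-8,9-dimethyldecal-5-ene-9-carbaldehyde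
Product: 14 (8S,9R,10S)-4,4-(ethylenedioxy)-9-{[3-methoxy-2,6-bis(methoxymethoxy)phenyl]methyl}-8,9-dimethyldecal-5-ene, via aryllithium 12 (not isolated), via lithium alkoxide 13 (not isolated)
Conditions: 11 (slight excess), n-BuLi, THF, 0 °C; then 6, −78 → 0 °C; then NH3 (l), Li (4 equiv), −78 °C; solid NH4Cl
Reagents that add atoms: none
Why: Directed ortho-metalation occurs at the only position flanked by two methoxymethoxy groups, and the aryllithium adds to the non-enolisable neopentyl aldehyde. The benzylic alkoxide is then cleaved at its C–O bond on the NH4Cl quench in the presence of lithium (tandem addition and dissolving-metal reduction of a benzylic alkoxide). Both C11 epimers converge on the CH2 compound and C8, C9 and C10 are not touched.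

Step 9
Reactants: 14 (8S,9R,10S)-4,4-(ethylenedioxy)-9-{[3-methoxy-2,6-bis(methoxymethoxy)phenyl]methyl}-8,9-dimethyldecal-5-ene
Product: 15 (8S,9R,10S)-9-{[3-methoxy-2,6-bis(methoxymethoxy)phenyl]methyl}-8,9-dimethyldecal-5-en-4-one
Conditions: 1 M aq. HCl, THF, 0 °C → rt, monitored closely
Reagents that add atoms: water, O
Why: Acid-catalysed acetal hydrolysis: the allylic dioxolane opens through a stabilised oxocarbenium ion much faster than aryl methoxymethyl ethers are cleaved, giving the conjugated C4(=O)–C5=C6 enone. H-10 is cross-conjugated to the carbonyl and therefore not at risk of epimerisation.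

Step 10
Reactants: 15 (8S,9R,10S)-9-{[3-methoxy-2,6-bis(methoxymethoxy)phenyl]methyl}-8,9-dimethyldecal-5-en-4-one
Product: 17 (5R,8S,9R,10S)-9-{[3-methoxy-2,6-bis(methoxymethoxy)phenyl]methyl}-5,8,9-trimethyl-cis-decalin-4-one (5α-CH3), via lithium enolate 16 (not isolated)
Conditions: Li (2.2 equiv), t-BuOH (1.0 equiv), NH3 (l)/THF, −78 °C; then MeI (5 equiv), −78 → −33 °C
Reagents that add atoms: iodomethane, CI
Why: Dissolving-metal reductive alkylation: two-electron reduction with protonation at C6 gives the regiodefined C4(O–)=C5 enolate, which is methylated at C5. In the ring B chair the C9 β-methyl is axial and 1,3 to C5, so MeI should enter anti to it, on the face of H-10; this is also the intrinsic preference of ring-fusion decalone enolates and gives the cis-fused ketone. Limited lithium and the absence of excess alcohol keep the arene out of the reduction.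

Step 11
Reactants: 17 (5R,8S,9R,10S)-9-{[3-methoxy-2,6-bis(methoxymethoxy)phenyl]methyl}-5,8,9-trimethyl-cis-decalin-4-one
Product: 19 (5R,8S,9R,10S)-9-{[3-methoxy-2,6-bis(methoxymethoxy)phenyl]methyl}-5,8,9-trimethyl-cis-decal-3-en-4-yl trifluoromethanesulfonate, via potassium enolate 18 (not isolated)
Conditions: KN(SiMe3)2, THF, −78 °C; PhN(SO2CF3)2, −78 → 0 °C
Reagents that add atoms: N-phenylbis(trifluoromethanesulfonimide), O=S(=O)(N(c1ccccc1)S(=O)(=O)C(F)(F)F)C(F)(F)F
Why: The ketone has α-hydrogens only at C3 because C5 is quaternary, so enolisation and O-sulfonylation can give only the C3=C4 enol triflate.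

Step 12
Reactants: 19 (5R,8S,9R,10S)-9-{[3-methoxy-2,6-bis(methoxymethoxy)phenyl]methyl}-5,8,9-trimethyl-cis-decal-3-en-4-yl trifluoromethanesulfonate
Product: 20 1-methoxy-2,4-bis(methoxymethoxy)-3-{[(1R,2S,4aR,8aS)-1,2,4a,5-tetramethyl-1,2,3,4,4a,7,8,8a-octahydronaphthalen-1-yl]methyl}benzene
Conditions: MeMgBr (3 equiv), Fe(acac)3 (10 mol%), THF/NMP, −30 → 0 °C
Reagents that add atoms: methylmagnesium bromide, C[Mg]Br
Why: Iron-catalysed Kumada-type cross-coupling of an alkenyl triflate with a methyl Grignard reagent is fast at low temperature and tolerates acetals and aryl ethers. It fixes the C4 methyl and the C3=C4 alkene without positional isomers.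

Step 13
Reactants: 20 1-methoxy-2,4-bis(methoxymethoxy)-3-{[(1R,2S,4aR,8aS)-1,2,4a,5-tetramethyl-1,2,3,4,4a,7,8,8a-octahydronaphthalen-1-yl]methyl}benzene
Product: 21 4-methoxy-2-{[(1R,2S,4aR,8aS)-1,2,4a,5-tetramethyl-1,2,3,4,4a,7,8,8a-octahydronaphthalen-1-yl]methyl}benzene-1,3-diol
Conditions: HCl (1.25 M in MeOH), THF, 0 °C → rt, degassed
Reagents that add atoms: none
Why: Acid-catalysed acetal exchange transfers both methoxymethyl groups to methanol. The dilute acid and low temperature are chosen to leave the trisubstituted alkene in place.

Step 14
Reactants: 21 4-methoxy-2-{[(1R,2S,4aR,8aS)-1,2,4a,5-tetramethyl-1,2,3,4,4a,7,8,8a-octahydronaphthalen-1-yl]methyl}benzene-1,3-diol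
Product: 22 4-methoxy-6-[(E)-phenyldiazenyl]-2-{[(1R,2S,4aR,8aS)-1,2,4a,5-tetramethyl-1,2,3,4,4a,7,8,8a-octahydronaphthalen-1-yl]methyl}benzene-1,3-diol
Conditions: PhN2BF4 (1.05 equiv), NaHCO3, THF/H2O, 0 °C
Reagents that add atoms: benzenediazonium tetrafluoroborate, N#[N+]c1ccccc1.F[B-](F)(F)F
Why: Azo coupling is an electrophilic aromatic substitution by a weak, non-acidic electrophile. It should take place at the only free position that is ortho to one hydroxyl and para to the other; the other free position is meta to both.

Step 15
Reactants: 22 4-methoxy-6-[(E)-phenyldiazenyl]-2-{[(1R,2S,4aR,8aS)-1,2,4a,5-tetramethyl-1,2,3,4,4a,7,8,8a-octahydronaphthalen-1-yl]methyl}benzene-1,3-diol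
Product: 24 5-methoxy-2-methyl-7-{[(1R,2S,4aR,8aS)-1,2,4a,5-tetramethyl-1,2,3,4,4a,7,8,8a-octahydronaphthalen-1-yl]methyl}-1,3-benzoxazol-6-ol, via aminoresorcinol 23 (not isolated)
Conditions: Na2S2O4, THF/H2O, 50 °C; extraction under argon; crude amine, MeC(OEt)3, pyridinium p-toluenesulfonate (cat.), EtOH, 70 °C
Reagents that add atoms: triethyl orthoacetate, CCOC(C)(OCC)OCC
Why: Dithionite cleaves the azo N=N bond reductively to the o-aminophenol and aniline without touching the alkene. Condensation with the orthoester closes the 2-methylbenzoxazole on the only hydroxyl ortho to the amine and leaves the other hydroxyl free.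

## Compound list

1 | cyclohex-2-en-1-one | O=C1C=CCCC1 | starting material
2 | 2-iodocyclohex-2-en-1-one | O=C1C(I)=CCCC1 | intermediate
3 | 6-iodo-1,4-dioxaspiro[4.5]dec-6-ene | IC1=CCCCC12OCCO2 | intermediate
4 | 6-ethenyl-1,4-dioxaspiro[4.5]dec-6-ene | C=CC1=CCCCC12OCCO2 | intermediate
5 | (E)-2-methylbut-2-enal | C/C=C(\C)C=O | starting material
6 | (8S,9R,10S)-4,4-(ethylenedioxy)-8,9-dimethyldecal-5-ene-9-carbaldehyde (8β-CH3, 9β-CH3, 9α-CHO, 10α-H) | O=C[C@]1(C)[C@@H](C)CC=C2[C@H]1CCCC23OCCO3 | intermediate
7 | 2,4-dihydroxybenzaldehyde | O=Cc1ccc(O)cc1O | starting material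
8 | 2,4-bis(methoxymethoxy)benzaldehyde | O=Cc1ccc(OCOC)cc1OCOC | intermediate
9 | 2,4-bis(methoxymethoxy)phenyl formate | O=COc1ccc(OCOC)cc1OCOC | intermediate
10 | 2,4-bis(methoxymethoxy)phenol | Oc1ccc(OCOC)cc1OCOC | intermediate
11 | 1-methoxy-2,4-bis(methoxymethoxy)benzene | COc1ccc(OCOC)cc1OCOC | intermediate
12 | [3-methoxy-2,6-bis(methoxymethoxy)phenyl]lithium | [Li]c1c(OCOC)ccc(OC)c1OCOC | intermediate
13 | lithium alkoxide of [(8S,9R,10S)-4,4-(ethylenedioxy)-8,9-dimethyldecal-5-en-9-yl][3-methoxy-2,6-bis(methoxymethoxy)phenyl]methanol (both C11 epimers) | [Li+].[O-]C(c1c(OCOC)ccc(OC)c1OCOC)[C@]1(C)[C@@H](C)CC=C2[C@H]1CCCC23OCCO3 | intermediate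
14 | (8S,9R,10S)-4,4-(ethylenedioxy)-9-{[3-methoxy-2,6-bis(methoxymethoxy)phenyl]methyl}-8,9-dimethyldecal-5-ene | COCOc1ccc(OC)c(OCOC)c1C[C@]1(C)[C@@H](C)CC=C2[C@H]1CCCC23OCCO3 | intermediate
15 | (8S,9R,10S)-9-{[3-methoxy-2,6-bis(methoxymethoxy)phenyl]methyl}-8,9-dimethyldecal-5-en-4-one | COCOc1ccc(OC)c(OCOC)c1C[C@]1(C)[C@@H](C)CC=C2[C@H]1CCCC2=O | intermediate
16 | lithium (8S,9R,10S)-9-{[3-methoxy-2,6-bis(methoxymethoxy)phenyl]methyl}-8,9-dimethyldecal-4-en-4-olate (C4=C5 enolate) | COCOc1ccc(OC)c(OCOC)c1C[C@]1(C)[C@@H](C)CCC2=C([O-])CCC[C@@H]12.[Li+] | intermediate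
17 | (5R,8S,9R,10S)-9-{[3-methoxy-2,6-bis(methoxymethoxy)phenyl]methyl}-5,8,9-trimethyl-cis-decalin-4-one | COCOc1ccc(OC)c(OCOC)c1C[C@]1(C)[C@@H](C)CC[C@@]2(C)C(=O)CCC[C@@H]12 | intermediate
18 | potassium (5R,8S,9R,10S)-9-{[3-methoxy-2,6-bis(methoxymethoxy)phenyl]methyl}-5,8,9-trimethyl-cis-decal-3-en-4-olate | COCOc1ccc(OC)c(OCOC)c1C[C@]1(C)[C@@H](C)CC[C@@]2(C)C([O-])=CCC[C@@H]12.[K+] | intermediate
19 | (5R,8S,9R,10S)-9-{[3-methoxy-2,6-bis(methoxymethoxy)phenyl]methyl}-5,8,9-trimethyl-cis-decal-3-en-4-yl trifluoromethanesulfonate | COCOc1ccc(OC)c(OCOC)c1C[C@]1(C)[C@@H](C)CC[C@@]2(C)C(OS(=O)(=O)C(F)(F)F)=CCC[C@@H]12 | intermediate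
20 | 1-methoxy-2,4-bis(methoxymethoxy)-3-{[(1R,2S,4aR,8aS)-1,2,4a,5-tetramethyl-1,2,3,4,4a,7,8,8a-octahydronaphthalen-1-yl]methyl}benzene | COCOc1ccc(OC)c(OCOC)c1C[C@]1(C)[C@@H](C)CC[C@@]2(C)C(C)=CCC[C@@H]12 | intermediate
21 | 4-methoxy-2-{[(1R,2S,4aR,8aS)-1,2,4a,5-tetramethyl-1,2,3,4,4a,7,8,8a-octahydronaphthalen-1-yl]methyl}benzene-1,3-diol | COc1ccc(O)c(C[C@]2(C)[C@@H](C)CC[C@@]3(C)C(C)=CCC[C@@H]23)c1O | intermediate
22 | 4-methoxy-6-[(E)-phenyldiazenyl]-2-{[(1R,2S,4aR,8aS)-1,2,4a,5-tetramethyl-1,2,3,4,4a,7,8,8a-octahydronaphthalen-1-yl]methyl}benzene-1,3-diol | COc1cc(/N=N/c2ccccc2)c(O)c(C[C@]2(C)[C@@H](C)CC[C@@]3(C)C(C)=CCC[C@@H]23)c1O | intermediate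
23 | 4-amino-6-methoxy-2-{[(1R,2S,4aR,8aS)-1,2,4a,5-tetramethyl-1,2,3,4,4a,7,8,8a-octahydronaphthalen-1-yl]methyl}benzene-1,3-diol | COc1cc(N)c(O)c(C[C@]2(C)[C@@H](C)CC[C@@]3(C)C(C)=CCC[C@@H]23)c1O | intermediate
24 | 5-methoxy-2-methyl-7-{[(1R,2S,4aR,8aS)-1,2,4a,5-tetramethyl-1,2,3,4,4a,7,8,8a-octahydronaphthalen-1-yl]methyl}-1,3-benzoxazol-6-ol | COc1cc2nc(C)oc2c(C[C@]2(C)[C@@H](C)CC[C@@]3(C)C(C)=CCC[C@@H]23)c1O | target

## Step count and least certain steps

Total step count: 15. Longest linear sequence: 12 steps (steps 1–4 and 8–15); the arene branch (steps 5–7) joins at step 8.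

Step 4 (key step).
- What may go wrong: ionisation of the dioxolane of 4 by the strongly Lewis-acidic catalyst, followed by oligomerisation of the diene; binding of the ketal oxygens to boron, which would stall the reaction with a dienophile as sluggish as 5; erosion of exo or facial selectivity.
- The sense of induction rests on a model. If the adduct turned out to be the mirror image, the enantiomeric catalyst would be used under the same conditions.
- Fallback (sets out from 4 and 5, returns at 6): the cycloaddition is run without a chiral catalyst (toluene, 110 °C, BHT, sealed vessel, or catalytic LiN(SO2CF3)2 in CH2Cl2) to give the racemic exo adduct F1. NaBH4 in MeOH reduces it to the racemic primary alcohol F2. Acylation with (1S)-camphanic chloride (pyridine, 4-(dimethylamino)pyridine) gives two diastereomeric esters, from which the (8S,9R,10S) camphanate F3 is separated by crystallisation or chromatography. Aqueous LiOH in THF/MeOH releases the enantiopure alcohol F4, and oxidation with TEMPO (cat.) and PhI(OAc)2 in CH2Cl2 regenerates 6.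

Step 8.
- What may go wrong: incomplete addition of the hindered 2,6-disubstituted aryllithium to the neopentyl aldehyde; over-reduction during the NH4Cl quench (partial ring reduction or loss of an aryl oxygen substituent), because lithium with an ammonium salt is a Birch-type medium.
- Fallback (sets out from 6 and 11, returns at 14): the addition is quenched with aqueous NH4Cl and the benzylic alcohol F5 (both C11 epimers) is isolated. It is converted with NaH, CS2 and MeI into the S-methyl xanthate F6, which is deoxygenated in a tin-free Barton–McCombie reaction ((Me3Si)3SiH, 2,2'-azobis(2-methylpropionitrile), toluene, 90 °C) to 14.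

Step 10.
- What may go wrong: proton transfer to the enolate before C-methylation, leaving the unmethylated ketone; enolate equilibration and a second methylation at C3; incomplete facial selectivity at C5; partial reduction of the electron-rich arene.
- Fallback (sets out from 15, returns at 17): 15 is reduced with Li/NH3 as before, but the enolate is trapped with Me3SiCl/Et3N as the trimethylsilyl enol ether F7. Simmons–Smith cyclopropanation (Et2Zn, CH2I2, CH2Cl2, 0 °C) is expected to occur on the same α-face, anti to the C9 methyl, and give the siloxycyclopropane F8. Opening of F8 with NaOH in MeOH (cleavage of the C4–CH2 bond and protonation) gives the angular methyl ketone 17.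

Step 14 (with the telescoped step 15).
- What may go wrong: electron-transfer oxidation of the very electron-rich resorcinol by the diazonium salt instead of C-coupling; slow coupling next to the bulky neopentyl substituent; air oxidation of 23 before ring closure.
- Fallback (sets out from 21, returns at 24): C-nitration of 21 with tert-butyl nitrite (THF, rt), a mild mononitration of phenols, gives the nitroresorcinol F9. F9 is reduced and cyclised in one pot (Fe powder, AcOH, MeC(OEt)3, 80 °C) to 24, which bypasses 22 and 23.

## Further compounds

F1 | step 4 | racemic 4,4-(ethylenedioxy)-8,9-dimethyldecal-5-ene-9-carbaldehyde (exo adduct, both enantiomers) | O=C[C@]1(C)[C@@H](C)CC=C2[C@H]1CCCC23OCCO3.O=C[C@@]1(C)[C@H](C)CC=C2[C@@H]1CCCC23OCCO3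
F2 | step 4 | racemic [4,4-(ethylenedioxy)-8,9-dimethyldecal-5-en-9-yl]methanol (both enantiomers) | OC[C@]1(C)[C@@H](C)CC=C2[C@H]1CCCC23OCCO3.OC[C@@]1(C)[C@H](C)CC=C2[C@@H]1CCCC23OCCO3
F3 | step 4 | [(8S,9R,10S)-4,4-(ethylenedioxy)-8,9-dimethyldecal-5-en-9-yl]methyl (1S,4R)-4,7,7-trimethyl-3-oxo-2-oxabicyclo[2.2.1]heptane-1-carboxylate | O=C(OC[C@]1(C)[C@@H](C)CC=C2[C@H]1CCCC23OCCO3)[C@@]12CC[C@@](C)(C(=O)O1)C2(C)C
F4 | step 4 | [(8S,9R,10S)-4,4-(ethylenedioxy)-8,9-dimethyldecal-5-en-9-yl]methanol | OC[C@]1(C)[C@@H](C)CC=C2[C@H]1CCCC23OCCO3
F5 | step 8 | [(8S,9R,10S)-4,4-(ethylenedioxy)-8,9-dimethyldecal-5-en-9-yl][3-methoxy-2,6-bis(methoxymethoxy)phenyl]methanol (both C11 epimers) | OC(c1c(OCOC)ccc(OC)c1OCOC)[C@]1(C)[C@@H](C)CC=C2[C@H]1CCCC23OCCO3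
F6 | step 8 | O-{[(8S,9R,10S)-4,4-(ethylenedioxy)-8,9-dimethyldecal-5-en-9-yl][3-methoxy-2,6-bis(methoxymethoxy)phenyl]methyl} S-methyl carbonodithioate | CSC(=S)OC(c1c(OCOC)ccc(OC)c1OCOC)[C@]1(C)[C@@H](C)CC=C2[C@H]1CCCC23OCCO3
F7 | step 10 | (8S,9R,10S)-9-{[3-methoxy-2,6-bis(methoxymethoxy)phenyl]methyl}-8,9-dimethyl-4-(trimethylsilyloxy)decal-4-ene (C4=C5 silyl enol ether) | COCOc1ccc(OC)c(OCOC)c1C[C@]1(C)[C@@H](C)CCC2=C(O[Si](C)(C)C)CCC[C@@H]12
F8 | step 10 | 4α,5α-methano-(8S,9R,10S)-9-{[3-methoxy-2,6-bis(methoxymethoxy)phenyl]methyl}-8,9-dimethyl-4β-(trimethylsilyloxy)decalin (siloxycyclopropane across C4–C5) | COCOc1ccc(OC)c(OCOC)c1C[C@]1(C)[C@@H](C)CC[C@@]23C[C@]2(O[Si](C)(C)C)CCC[C@@H]13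
F9 | step 14 | 4-methoxy-6-nitro-2-{[(1R,2S,4aR,8aS)-1,2,4a,5-tetramethyl-1,2,3,4,4a,7,8,8a-octahydronaphthalen-1-yl]methyl}benzene-1,3-diol | COc1cc([N+](=O)[O-])c(O)c(C[C@]2(C)[C@@H](C)CC[C@@]3(C)C(C)=CCC[C@@H]23)c1O
A1 | alternative 1 | acyclic triene: tert-butyldimethylsilyl (Z)-dienol ether of (7S,8S)-8-{[3-methoxy-2,6-bis(methoxymethoxy)phenyl]methyl}-7,8-dimethyldeca-1,3,9-trien-3-ol | COCOc1ccc(OC)c(OCOC)c1C[C@](C)([C@@H](C)CC/C=C(O[Si](C)(C)C(C)(C)C)/C=C)C=C
A2 | alternative 1 | decalin C3=C4 tert-butyldimethylsilyl enol ether (C5 hydrogen not controlled) | COCOc1ccc(OC)c(OCOC)c1C[C@]1(C)[C@@H](C)CCC2C(O[Si](C)(C)C(C)(C)C)=CCC[C@@H]12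
A3 | alternative 2 | 2-ethenyl-3-{[3-methoxy-2,6-bis(methoxymethoxy)phenyl]methyl}-3,5,6-trimethylbicyclo[2.2.2]oct-5-en-2-ol (vinyl and arylmethyl syn to the C5=C6 bridge) | C=C[C@@]1(O)[C@@](C)(Cc2c(OCOC)ccc(OC)c2OCOC)[C@@H]2CC[C@H]1C(C)=C2C
A4 | alternative 2 | cis-fused 9-arylmethyl-4,5,9-trimethyldecal-3-en-8-one | COCOc1ccc(OC)c(OCOC)c1C[C@]1(C)C(=O)CC[C@@]2(C)C(C)=CCC[C@@H]12
A5 | alternative 3 | 4-hydroxy-3-(propan-2-yloxy)-2-{[(1R,2S,4aR,8aS)-1,2,4a,5-tetramethyl-1,2,3,4,4a,7,8,8a-octahydronaphthalen-1-yl]methyl}-4-[(trimethylsilyl)ethynyl]cyclobut-2-en-1-one | CC(C)OC1=C(C[C@]2(C)[C@@H](C)CC[C@@]3(C)C(C)=CCC[C@@H]23)C(=O)C1(O)C#C[Si](C)(C)C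
A6 | alternative 3 | 2-(decalinylmethyl)-3-(propan-2-yloxy)-6-(trimethylsilyl)-1,4-benzoquinone | CC(C)OC1=C(C[C@]2(C)[C@@H](C)CC[C@@]3(C)C(C)=CCC[C@@H]23)C(=O)C([Si](C)(C)C)=CC1=O
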